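**Assumption:** the SMILES is read literally, which in germacrane-type locants gives (1S,4S,8S,10R) with the C4–C5 and C1–C10 bonds trans on the oxolane, a (Z)-angelate and a 5E enol-lactone alkene; (S)-(+)-linalool of high ee is taken as purchasable.

**Locants used:** C1 oxolane CH, C4 oxolane C(Me), C5 =CH, C6 enol-ether carbon, C7=C11 butenolide alkene, C8 CH–O, C9 CH2, C10 C(OH)Me, C12 lactone C=O, C13 CH2O.

## Retrosynthetic overview

1. Target ⇒ bis-silyl macrocycle 22 (desilylation, C13 acetylation). The ten-membered ring is closed last at C5=C6 by intramolecular vinylogous aldol condensation of the butenolide C6H2 onto the C4 aldehyde.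
2. The C8 stereocentre comes from CBS reduction of C8 ketone 14; the butenolide C7=C11 comes from dehydrogenation of a 1,4-keto lactone.
3. Key disconnection C7–C8 (with C8–C9 and C11–C13 in the same flask): a C8 acyl anion (2-silyl-1,3-dithiane linchpin) opens epoxide 5, relays by Brook rearrangement and adds 1,4 to furan-2(5H)-one; the enolate is hydroxymethylated.
4. Epoxide 5 ⇐ (S)-linalool by allylic oxidation, Sharpless epoxidation with in-situ 5-exo etherification (sets C1 and C10), then epoxide closure.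
5. Ring order: oxolane (step 2) → lactone ring brought in intact (step 4) → ten-membered carbocycle (step 9).

## Route

Step 1
Reactants: 1 (S)-(+)-linalool
Product: 2 (2E,6S)-2,6-dimethylocta-2,7-diene-1,6-diol
Conditions: SeO2 (20 mol%), t-BuOOH (2 equiv), salicylic acid (10 mol%), CH2Cl2, 25 °C
Reagents that add atoms: tert-butyl hydroperoxide, CC(C)(C)OO
Why: SeO2-catalysed allylic oxidation (ene reaction then [2,3]-sigmatropic shift) hydroxylates only the E-methyl of the trisubstituted alkene, while the vinyl carbinol has no allylic C–H and the C4 stereocentre is untouched.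

Step 2
Reactants: 2 (2E,6S)-2,6-dimethylocta-2,7-diene-1,6-diol
Product: 4 (2R)-2-[(2S,5S)-5-ethenyl-5-methyloxolan-2-yl]propane-1,2-diol, via epoxy diol 3 (not isolated)
Conditions: Ti(OiPr)4 (20 mol%), D-(−)-diethyl tartrate (24 mol%), t-BuOOH, 4 Å MS, CH2Cl2, −20 °C; then camphorsulfonic acid (10 mol%), 0 °C
Reagents that add atoms: tert-butyl hydroperoxide, CC(C)(C)OO
Why: Sharpless asymmetric epoxidation of the primary E-allylic alcohol with the D-tartrate gives the (2R,3R)-epoxide, and the tertiary C4 hydroxyl then opens it 5-exo at C1 with inversion (C3-selective opening of a 2,3-epoxy alcohol), which sets C1 (S) and C10 (R) and places the two side arms trans on the oxolane.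

Step 3
Reactants: 4 (2R)-2-[(2S,5S)-5-ethenyl-5-methyloxolan-2-yl]propane-1,2-diol
Product: 5 (2S,5S)-2-ethenyl-2-methyl-5-[(2R)-2-methyloxiran-2-yl]oxolane
Conditions: NaH (2.2 equiv), 1-(p-toluenesulfonyl)imidazole (1.05 equiv), THF, 0 → 25 °C
Reagents that add atoms: none
Why: selective sulfonylation of the primary hydroxyl followed by intramolecular Williamson displacement by the tertiary alkoxide closes the 2,2-disubstituted epoxide without breaking the C10–O bond, so C10 stays R.

Step 4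
Reactants: 5 (2S,5S)-2-ethenyl-2-methyl-5-[(2R)-2-methyloxiran-2-yl]oxolane; 6 2-(trimethylsilyl)-1,3-dithiane; 7 furan-2(5H)-one
Product: 12 trans-3-[(tert-butyldimethylsilyloxy)methyl]-4-{2-[(2R)-2-[(2S,5S)-5-ethenyl-5-methyloxolan-2-yl]-2-hydroxypropyl]-1,3-dithian-2-yl}oxolan-2-one (both 3,4-trans isomers), via lithiated silyl dithiane 8 (not isolated), via relay carbanion 9 (not isolated), via lactone enolate 10 (not isolated), via bis-silyl ether 11 (not isolated)
Conditions: 6, n-BuLi, THF, −78 → −20 °C; 5, −78 → −30 °C; HMPA then 7, −78 °C; CH2O (g), −78 → −40 °C; TBSCl, → 0 °C; aq. citric acid/MeOH work-up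
Reagents that add atoms: formaldehyde, C=O; tert-butyldimethylsilyl chloride, CC(C)(C)[Si](C)(C)Cl
Why: Proposed new method: the lithiated silyl dithiane, an acyl anion equivalent for C8, opens the epoxide at its CH2 terminus (Corey–Seebach alkylation), a 1,4-Brook rearrangement then moves silicon to the tertiary alkoxide and regenerates a dithiane carbanion (anion relay chemistry), which in HMPA adds 1,4 to the butenolide so that the acyl carbon C8 is joined to the normally electrophilic β-carbon C7 (the dithiane conjugate addition–enolate trapping known from lignan lactone synthesis), and the lactone enolate is captured trans by formaldehyde and silylated; each event has close precedent, only their union in one flask is new, and the two lactone stereocentres formed without control are erased in step 5.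

Step 5
Reactants: 12 trans-3-[(tert-butyldimethylsilyloxy)methyl]-4-{2-[(2R)-2-[(2S,5S)-5-ethenyl-5-methyloxolan-2-yl]-2-hydroxypropyl]-1,3-dithian-2-yl}oxolan-2-one
Product: 14 3-[(tert-butyldimethylsilyloxy)methyl]-4-{(3R)-3-[(2S,5S)-5-ethenyl-5-methyloxolan-2-yl]-3-hydroxybutanoyl}furan-2(5H)-one, via keto lactone 13 (not isolated)
Conditions: IBX (2.5 equiv), DMSO/H2O (20:1), 25 °C; then IBX (2.5 equiv), 70 °C
Reagents that add atoms: water, O
Why: IBX first cleaves the dithiane oxidatively to the C8 ketone and then dehydrogenates the 1,4-keto lactone through its enol (IBX ketone dehydrogenation), and because C10 is quaternary only the C7 side can be desaturated, any C6=C7 isomer tautomerising to the conjugated C7=C11 butenolide.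

Step 6
Reactants: 14 3-[(tert-butyldimethylsilyloxy)methyl]-4-{(3R)-3-[(2S,5S)-5-ethenyl-5-methyloxolan-2-yl]-3-hydroxybutanoyl}furan-2(5H)-one
Product: 15 3-[(tert-butyldimethylsilyloxy)methyl]-4-{(1S,3R)-3-[(2S,5S)-5-ethenyl-5-methyloxolan-2-yl]-1,3-dihydroxybutyl}furan-2(5H)-one
Conditions: (R)-1-methyl-3,3-diphenyltetrahydro-1H,3H-pyrrolo[1,2-c][1,3,2]oxazaborole ((R)-Me-CBS, 20 mol%), catecholborane (2.5 equiv), toluene, −78 °C
Reagents that add atoms: none
Why: Corey–Bakshi–Shibata reduction in which the alkenyl (butenolide) arm is the large group, so the (R)-oxazaborolidine delivers hydride under reagent control to give the 8S carbinol (1,3-syn to the C10 hydroxyl), catecholborane at −78 °C sparing the lactone, the conjugated alkene and the vinyl group.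

Step 7
Reactants: 15 3-[(tert-butyldimethylsilyloxy)methyl]-4-{(1S,3R)-3-[(2S,5S)-5-ethenyl-5-methyloxolan-2-yl]-1,3-dihydroxybutyl}furan-2(5H)-one; 16 angelic acid
Product: 18 (1S,3R)-1-{4-[(tert-butyldimethylsilyloxy)methyl]-5-oxo-2,5-dihydrofuran-3-yl}-3-[(2S,5S)-5-ethenyl-5-methyloxolan-2-yl]-3-hydroxybutyl (2Z)-2-methylbut-2-enoate, via mixed anhydride 17 (not isolated)
Conditions: 16, 2,4,6-trichlorobenzoyl chloride, Et3N, toluene, 25 °C; then 15, 75 °C
Reagents that add atoms: none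
Why: Yamaguchi mixed-anhydride esterification acylates the secondary C8 hydroxyl only (the C10 hydroxyl is tertiary) and transfers the angeloyl group without Z-to-E isomerisation to the tiglate.

Step 8
Reactants: 18 (1S,3R)-1-{4-[(tert-butyldimethylsilyloxy)methyl]-5-oxo-2,5-dihydrofuran-3-yl}-3-[(2S,5S)-5-ethenyl-5-methyloxolan-2-yl]-3-hydroxybutyl (2Z)-2-methylbut-2-enoate
Product: 19 (1S,3R)-1-{4-[(tert-butyldimethylsilyloxy)methyl]-5-oxo-2,5-dihydrofuran-3-yl}-3-[(2S,5S)-5-formyl-5-methyloxolan-2-yl]-3-hydroxybutyl (2Z)-2-methylbut-2-enoate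
Conditions: OsO4 (2 mol%), NaIO4 (4 equiv), 2,6-lutidine, dioxane/H2O (3:1), 25 °C
Reagents that add atoms: sodium periodate, [Na+].[O-]I(=O)(=O)=O
Why: Lemieux–Johnson cleavage, in which OsO4 dihydroxylates only the electron-rich terminal vinyl group (the angelate and butenolide alkenes are electron-poor and more substituted) and periodate cleaves the diol to a non-enolisable aldehyde, so C4 cannot epimerise.

Step 9
Reactants: 19 (1S,3R)-1-{4-[(tert-butyldimethylsilyloxy)methyl]-5-oxo-2,5-dihydrofuran-3-yl}-3-[(2S,5S)-5-formyl-5-methyloxolan-2-yl]-3-hydroxybutyl (2Z)-2-methylbut-2-enoate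
Product: 22 (1S,4S,5E,8S,10R)-8-angeloyloxy-13-(tert-butyldimethylsilyloxy)-10-(triethylsilyloxy)-1,4-epoxygermacra-5,7(11)-dien-12,6-olide, via silyloxyfuran 20 (not isolated), via silyl aldolate 21 (not isolated)
Conditions: TESOTf (3.5 equiv), i-Pr2NEt (5 equiv), CH2Cl2 (1 mM, slow addition of 19), −78 → 0 °C; then DBU (3 equiv), 25 °C
Reagents that add atoms: triethylsilyl trifluoromethanesulfonate, CC[Si](CC)(CC)OS(=O)(=O)C(F)(F)F
Why: the silyl triflate and amine turn the butenolide into a 2-silyloxyfuran that attacks the silyl-activated aldehyde intramolecularly (vinylogous Mukaiyama aldol), and DBU then expels silanolate through the furanolate (E1cB) to give the cis-in-ring 5E enol lactone, the geometry that avoids an in-ring trans alkene next to the fused butenolide.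

Step 10
Reactants: 22 (1S,4S,5E,8S,10R)-8-angeloyloxy-13-(tert-butyldimethylsilyloxy)-10-(triethylsilyloxy)-1,4-epoxygermacra-5,7(11)-dien-12,6-olide
Product: 24 (1S,4S,5E,8S,10R)-13-acetoxy-8-angeloyloxy-10-hydroxy-1,4-epoxygermacra-5,7(11)-dien-12,6-olide (CNP0162854.1), via macrocyclic diol 23 (not isolated)
Conditions: HF·pyridine, pyridine/THF, 0 → 25 °C; then Ac2O, 4-(dimethylamino)pyridine (cat.), 0 °C
Reagents that add atoms: acetic anhydride, CC(=O)OC(C)=O
Why: fluoride removes both silyl ethers and the primary allylic C13 hydroxyl is then acetylated selectively because the only other free hydroxyl is tertiary, no stereocentre being touched.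

## Compound list

1 | (S)-(+)-linalool, (3S)-3,7-dimethylocta-1,6-dien-3-ol | CC(C)=CCC[C@@](C)(C=C)O | starting material
2 | (2E,6S)-2,6-dimethylocta-2,7-diene-1,6-diol | OC/C(C)=C/CC[C@@](C)(C=C)O | intermediate
3 | (3S)-5-[(2R,3R)-3-(hydroxymethyl)-3-methyloxiran-2-yl]-3-methylpent-1-en-3-ol | OC[C@@]1(C)O[C@@H]1CC[C@@](C)(C=C)O | intermediate (not isolated)
4 | (2R)-2-[(2S,5S)-5-ethenyl-5-methyloxolan-2-yl]propane-1,2-diol | OC[C@@](C)(O)[C@@H]1CC[C@@](C)(C=C)O1 | intermediate
5 | (2S,5S)-2-ethenyl-2-methyl-5-[(2R)-2-methyloxiran-2-yl]oxolane | C1[C@@](C)(O1)[C@@H]2CC[C@@](C)(C=C)O2 | intermediate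
6 | 2-(trimethylsilyl)-1,3-dithiane | C[Si](C)(C)C1SCCCS1 | starting material
7 | furan-2(5H)-one | O=C1OCC=C1 | starting material
8 | 2-lithio-2-(trimethylsilyl)-1,3-dithiane | [Li]C1([Si](C)(C)C)SCCCS1 | intermediate (not isolated)
9 | 2-lithio-1,3-dithiane bearing at C2 the (2R)-2-[(2S,5S)-5-ethenyl-5-methyloxolan-2-yl]-2-(trimethylsilyloxy)propyl group | [Li]C1(C[C@@](C)(O[Si](C)(C)C)[C@@H]2CC[C@@](C)(C=C)O2)SCCCS1 | intermediate (not isolated)
10 | lithium enolate of the 4-(2-alkyl-1,3-dithian-2-yl)oxolan-2-one formed by 1,4-addition of 9 to 7 (C7 unassigned) | [Li]OC1=CC(CO1)C2(C[C@@](C)(O[Si](C)(C)C)[C@@H]3CC[C@@](C)(C=C)O3)SCCCS2 | intermediate (not isolated)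
11 | 3,4-trans lactone as 12 but with the C10 hydroxyl as its trimethylsilyl ether | O=C1OCC(C1CO[Si](C)(C)C(C)(C)C)C2(C[C@@](C)(O[Si](C)(C)C)[C@@H]3CC[C@@](C)(C=C)O3)SCCCS2 | intermediate (not isolated)
12 | trans-3-[(tert-butyldimethylsilyloxy)methyl]-4-{2-[(2R)-2-[(2S,5S)-5-ethenyl-5-methyloxolan-2-yl]-2-hydroxypropyl]-1,3-dithian-2-yl}oxolan-2-one (both 3,4-trans isomers; lactone centres unassigned) | O=C1OCC(C1CO[Si](C)(C)C(C)(C)C)C2(C[C@@](C)(O)[C@@H]3CC[C@@](C)(C=C)O3)SCCCS2 | intermediate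
13 | trans-3-[(tert-butyldimethylsilyloxy)methyl]-4-{(3R)-3-[(2S,5S)-5-ethenyl-5-methyloxolan-2-yl]-3-hydroxybutanoyl}oxolan-2-one | O=C1OCC(C1CO[Si](C)(C)C(C)(C)C)C(=O)C[C@@](C)(O)[C@@H]2CC[C@@](C)(C=C)O2 | intermediate (not isolated)
14 | 3-[(tert-butyldimethylsilyloxy)methyl]-4-{(3R)-3-[(2S,5S)-5-ethenyl-5-methyloxolan-2-yl]-3-hydroxybutanoyl}furan-2(5H)-one | O=C1OCC(C(=O)C[C@@](C)(O)[C@@H]2CC[C@@](C)(C=C)O2)=C1CO[Si](C)(C)C(C)(C)C | intermediate
15 | 3-[(tert-butyldimethylsilyloxy)methyl]-4-{(1S,3R)-3-[(2S,5S)-5-ethenyl-5-methyloxolan-2-yl]-1,3-dihydroxybutyl}furan-2(5H)-one | O=C1OCC([C@@H](O)C[C@@](C)(O)[C@@H]2CC[C@@](C)(C=C)O2)=C1CO[Si](C)(C)C(C)(C)C | intermediate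
16 | angelic acid, (2Z)-2-methylbut-2-enoic acid | C/C=C(/C)C(O)=O | starting material
17 | angelic 2,4,6-trichlorobenzoic anhydride | C/C=C(/C)C(=O)OC(=O)c1c(Cl)cc(Cl)cc1Cl | intermediate (not isolated)
18 | (1S,3R)-1-{4-[(tert-butyldimethylsilyloxy)methyl]-5-oxo-2,5-dihydrofuran-3-yl}-3-[(2S,5S)-5-ethenyl-5-methyloxolan-2-yl]-3-hydroxybutyl (2Z)-2-methylbut-2-enoate | C/C=C(/C)C(=O)O[C@@H](C[C@@](C)(O)[C@@H]1CC[C@@](C)(C=C)O1)C2=C(CO[Si](C)(C)C(C)(C)C)C(=O)OC2 | intermediate
19 | (1S,3R)-1-{4-[(tert-butyldimethylsilyloxy)methyl]-5-oxo-2,5-dihydrofuran-3-yl}-3-[(2S,5S)-5-formyl-5-methyloxolan-2-yl]-3-hydroxybutyl (2Z)-2-methylbut-2-enoate | C/C=C(/C)C(=O)O[C@@H](C[C@@](C)(O)[C@@H]1CC[C@@](C)(C=O)O1)C2=C(CO[Si](C)(C)C(C)(C)C)C(=O)OC2 | intermediate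
20 | 2-(triethylsilyloxy)furan form of 19 with the C10 hydroxyl as its triethylsilyl ether | C/C=C(/C)C(=O)O[C@@H](C[C@@](C)(O[Si](CC)(CC)CC)[C@@H]1CC[C@@](C)(C=O)O1)c2coc(O[Si](CC)(CC)CC)c2CO[Si](C)(C)C(C)(C)C | intermediate (not isolated)
21 | ten-membered aldol adduct: C5 triethylsilyloxy and C6–H butenolide (C5 and C6 unassigned), otherwise as 22 | C/C=C(/C)C(=O)O[C@H]1C[C@@](C)(O[Si](CC)(CC)CC)[C@@H]2CC[C@@](C)(C(O[Si](CC)(CC)CC)C3OC(=O)C(CO[Si](C)(C)C(C)(C)C)=C31)O2 | intermediate (not isolated)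
22 | (1S,4S,5E,8S,10R)-8-angeloyloxy-13-(tert-butyldimethylsilyloxy)-10-(triethylsilyloxy)-1,4-epoxygermacra-5,7(11)-dien-12,6-olide | C/C=C(/C)C(=O)O[C@H]1C[C@@](C)(O[Si](CC)(CC)CC)[C@@H]2CC[C@@](C)(/C=C3/OC(=O)C(CO[Si](C)(C)C(C)(C)C)=C31)O2 | intermediate
23 | (1S,4S,5E,8S,10R)-8-angeloyloxy-10,13-dihydroxy-1,4-epoxygermacra-5,7(11)-dien-12,6-olide | C/C=C(/C)C(=O)O[C@H]1C[C@@](C)(O)[C@@H]2CC[C@@](C)(/C=C3/OC(=O)C(CO)=C31)O2 | intermediate (not isolated)
24 | (1S,4S,5E,8S,10R)-13-acetoxy-8-angeloyloxy-10-hydroxy-1,4-epoxygermacra-5,7(11)-dien-12,6-olide | C/C=C(/C)C(=O)O[C@H]1C[C@@](C)(O)[C@@H]2CC[C@@](C)(/C=C3/OC(=O)C(COC(C)=O)=C31)O2 | target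

## Step count and risks

Total step count: 10. Longest linear sequence: 10 steps (1 → 24); compounds 6, 7 and 16 enter as purchased.

**Step 9 (most likely to fail).** The aldol is reversible, the aldehyde is neopentyl-like, and the ten-membered ring must span a 2,5-trans oxolane. The fallback sets out from 18 and comes back at 22, replacing the condensation by an irreversible intramolecular Horner–Wadsworth–Emmons olefination. Treat 18 with TESOTf/i-Pr2NEt to form the 2-silyloxyfuran F4 (C10–O silylated as well). Brominate it at C6 with NBS at −78 °C to the 5-bromobutenolide F5. Heat with P(OEt)3 (Michaelis–Arbuzov) to the C6 phosphonate F6. Cleave the vinyl group with OsO4/NaIO4 to the phosphonate aldehyde F7. Cyclise with LiCl/DBU in MeCN at high dilution to 22.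

**Step 4.** The hindered relay carbanion may deprotonate 7 at C5 instead of adding 1,4, and Brook transfer to a tertiary alkoxide may be slow. The fallback sets out from 5 and comes back at 12, giving up the silyl relay. Open 5 with plain 2-lithio-1,3-dithiane and isolate the hydroxy dithiane F1. In a separate operation convert F1 into its O,C-dilithio derivative (t-BuLi, THF/HMPA, −78 °C). Then add 7, CH2O and one equivalent of TBSCl (primary alkoxide only) to reach 12 after aqueous work-up.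

**Step 5.** The tertiary β-hydroxy ketone may dehydrate or the dithiane may over-oxidise under hot IBX. The fallback sets out from 12 and comes back at 14, making the C7=C11 bond before the ketone is unmasked. Lithium diisopropylamide (2.2 equiv) then PhSeBr selenates the lactone α-carbon of 12 (the dithiane carbon carries no hydrogen), trans to the dithianyl group, giving the selenide F2. H2O2/pyridine effects selenoxide syn-elimination toward C7–H to the dithianyl butenolide F3. MeI/CaCO3 in aqueous MeCN then hydrolyses the dithiane to 14.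

Further compounds
F1 | step 4 | (2R)-1-(1,3-dithian-2-yl)-2-[(2S,5S)-5-ethenyl-5-methyloxolan-2-yl]propan-2-ol | C1CSC(SC1)C[C@@](C)(O)[C@@H]2CC[C@@](C)(C=C)O2
F2 | step 5 | 12 carrying a phenylselanyl group on the lactone α-carbon (C11) | O=C1OCC(C1(CO[Si](C)(C)C(C)(C)C)[Se]c2ccccc2)C3(C[C@@](C)(O)[C@@H]4CC[C@@](C)(C=C)O4)SCCCS3
F3 | step 5 | 3-[(tert-butyldimethylsilyloxy)methyl]-4-{2-[(2R)-2-[(2S,5S)-5-ethenyl-5-methyloxolan-2-yl]-2-hydroxypropyl]-1,3-dithian-2-yl}furan-2(5H)-one | O=C1OCC(C2(C[C@@](C)(O)[C@@H]3CC[C@@](C)(C=C)O3)SCCCS2)=C1CO[Si](C)(C)C(C)(C)C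
F4 | step 9 | 2-(triethylsilyloxy)furan form of 18 with the C10 hydroxyl as its triethylsilyl ether | C/C=C(/C)C(=O)O[C@@H](C[C@@](C)(O[Si](CC)(CC)CC)[C@@H]1CC[C@@](C)(C=C)O1)c2coc(O[Si](CC)(CC)CC)c2CO[Si](C)(C)C(C)(C)C
F5 | step 9 | C6-bromo butenolide (5-bromofuran-2(5H)-one) derived from F4, C10 triethylsilyl ether | C/C=C(/C)C(=O)O[C@@H](C[C@@](C)(O[Si](CC)(CC)CC)[C@@H]1CC[C@@](C)(C=C)O1)C2=C(CO[Si](C)(C)C(C)(C)C)C(=O)OC2Br
F6 | step 9 | C6 diethyl phosphonate derived from F5 | C/C=C(/C)C(=O)O[C@@H](C[C@@](C)(O[Si](CC)(CC)CC)[C@@H]1CC[C@@](C)(C=C)O1)C2=C(CO[Si](C)(C)C(C)(C)C)C(=O)OC2P(=O)(OCC)OCC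
F7 | step 9 | C6 diethyl phosphonate with the C4 vinyl group cleaved to the aldehyde | C/C=C(/C)C(=O)O[C@@H](C[C@@](C)(O[Si](CC)(CC)CC)[C@@H]1CC[C@@](C)(C=O)O1)C2=C(CO[Si](C)(C)C(C)(C)C)C(=O)OC2P(=O)(OCC)OCC
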